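**Plan**

1. Retrosynthesis: remove the C7 allyl ester; derive the 1β-ol and the 2β,3β-epoxide from a ring A 2-en-1-one; cut C3–C4 and C4–C5 (two intramolecular Michael additions of a C10 propionate) and C1–C10 (acryloyl-anion addition); cut C13–C16 (ketyl–alkyne cyclisation); last, cut C11–C12 and C8–C9 together (intramolecular Diels–Alder).
2. Enabling feature: ring C (C8–C9–C11–C12–C13–C14) is a cyclohexane oxygenated at C13 that shares its C8–C9 edge with five-membered ring B, whose C10 (next to C9) carries oxygen. With C10 written as a ketone, C9=C11 is a vinyl ketone, C12=C13(OSi)–C14=C8 is a 2-silyloxydiene, and C10–C5–C6 is a three-atom tether.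
3. Forward order: acyclic trienone → rings B and C in one cycloaddition → ring B enone → lactone ring → ring D → ring A → enone, epoxide, carbinol → free acid.
4. Stereochemistry: C8 and C9 from a chiral Lewis acid in the cycloaddition; C10 by convex-face addition; C5 by delivery from the C10 oxygen; C4 and C13 by ring constraint; C6 by equilibration; C2/C3 and C1 by the lactone bridge and the epoxide.
5. Helpers put in and taken out: the second allyl ester (leaves as CO2 and propene while creating the ring B enone), the triisopropylsilyl enol ether (masks the C13 ketone), the C-silyl group on the alkyne, methoxyallene (masked acryloyl group), and the C7 allyl ester.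

Key step: step 7

Remark: gibberellane numbering (C1–C19) is used for all intermediates; β is the face of ring B that carries H5, H9, C15 and the C6 carboxyl in the target, α the face of the lactone bridge and C14.
Remark: compounds 16–19 are carried as mixtures of epimers at C4 and C6 (left undefined in their SMILES); both centres are fixed in step 14.

**Route**

Step 1
Reactants: 1 diallyl malonate; 2 2-chloro-N-methoxy-N-methylacetamide
Product: 3 diallyl 2-{2-[methoxy(methyl)amino]-2-oxoethyl}malonate
Conditions: NaH (1.0 equiv), 1 (1.5 equiv), NaI (cat.), THF, 0 °C → rt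
Reagents that add atoms: none
Why: SN2 alkylation of the sodium malonate by an α-chloro amide (malonic ester alkylation), with excess malonate suppressing dialkylation and no stereocenter formed.

Step 2
Reactants: 4 but-3-yn-2-ol (racemic); 5 3-bromo-1-(trimethylsilyl)prop-1-yne
Product: 6 7-(trimethylsilyl)hepta-3,6-diyn-2-ol (racemic)
Conditions: CuI (10 mol%), Bu4NI (10 mol%), K2CO3 (1.5 equiv), DMF, rt
Reagents that add atoms: none
Why: the copper acetylide of the terminal alkyne displaces the propargylic bromide (copper-catalysed alkyne–propargyl halide coupling to a skipped diyne), and the carbinol stereocenter is removed in step 3.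

Step 3
Reactants: 6 7-(trimethylsilyl)hepta-3,6-diyn-2-ol
Product: 7 7-(trimethylsilyl)hepta-3,6-diyn-2-one
Conditions: Dess–Martin periodinane (1.2 equiv), CH2Cl2, 0 °C; used at once
Reagents that add atoms: none
Why: Dess–Martin oxidation of a secondary propargylic alcohol under neutral conditions that should not isomerise the skipped diyne.

Step 4
Reactants: 3 diallyl 2-{2-[methoxy(methyl)amino]-2-oxoethyl}malonate; 7 7-(trimethylsilyl)hepta-3,6-diyn-2-one
Product: 8 diallyl 2-{2-[methoxy(methyl)amino]-2-oxoethyl}-2-[(4E)-6-oxo-1-(trimethylsilyl)hept-4-en-1-yn-4-yl]malonate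
Conditions: Cs2CO3 (10 mol%), THF, −20 → 0 °C
Reagents that add atoms: none
Why: base-catalytic Michael addition of the tertiary malonate anion to the β-carbon (C8) of the ynone, with the (E)-enone (bulky malonate carbon trans to acetyl) expected as the thermodynamic isomer.

Step 5
Reactants: 8 enone malonate
Product: 9 diallyl 2-{2-[methoxy(methyl)amino]-2-oxoethyl}-2-[(4E)-6-(triisopropylsilyloxy)-1-(trimethylsilyl)hepta-4,6-dien-1-yn-4-yl]malonate
Conditions: LiN(i-Pr)2 (1.05 equiv), THF, −78 °C; i-Pr3SiOTf, −78 → −40 °C
Reagents that add atoms: triisopropylsilyl trifluoromethanesulfonate CC(C)[Si](OS(=O)(=O)C(F)(F)F)(C(C)C)C(C)C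
Why: kinetic α′-deprotonation of the methyl ketone and O-silylation of the cross-conjugated dienolate give the 2-silyloxy-1,3-diene, the esters having no α-hydrogen and the amide CH2 being far less acidic.

Step 6
Reactants: 9 silyloxydiene Weinreb amide
Product: 11 diallyl 2-(2-oxobut-3-en-1-yl)-2-[(4E)-6-(triisopropylsilyloxy)-1-(trimethylsilyl)hepta-4,6-dien-1-yn-4-yl]malonate, via bromomagnesium hemiaminal 10 (not isolated)
Conditions: CH2=CHMgBr (1.3 equiv), THF, −40 → 0 °C; cold 0.5 M aq. HCl work-up; kept cold and used directly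
Reagents that add atoms: vinylmagnesium bromide C=C[Mg]Br
Why: Weinreb ketone synthesis, in which the chelated tetrahedral adduct prevents over-addition and releases the vinyl ketone only on acidic work-up, which also keeps the liberated amine from adding to the enone.

Step 7
Reactants: 11 trienone
Product: 12 diallyl (3aR,7aS)-3-oxo-6-(triisopropylsilyloxy)-7a-[3-(trimethylsilyl)prop-2-yn-1-yl]-2,3,3a,4,5,7a-hexahydro-1H-indene-1,1-dicarboxylate (cis-fused; ring B with C10 ketone and C6 diester, ring C with C13=C14 silyl enol ether, 8β-propargyl arm, 9β-H)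
Conditions: (S)-3,3-diphenyl-1-(2-methylphenyl)tetrahydro-1H,3H-pyrrolo[1,2-c][1,3,2]oxazaborole (20 mol%), HN(SO2CF3)2 (20 mol%), CH2Cl2, −78 → −20 °C
Reagents that add atoms: none
Why: The boron Lewis acid binds the C10 carbonyl of the s-trans vinyl ketone and lowers its LUMO, so that the 4π unit C12=C13(OSi)–C14=C8 and the 2π bond C9=C11 combine in a concerted, asynchronous [4+2] cycloaddition in which C11–C12 is the more advanced bond. The closest known reaction type is the oxazaborolidinium-catalysed enantioselective Diels–Alder reaction of 2-silyloxydienes with enones, in its intramolecular 1,6,8-nonatrien-3-one form. Ring C is closed as the six-membered ring of the [4+2] event (bonds C11–C12 and C8–C9), and ring B is closed by the same C8–C9 bond as the fused five-membered ring of a type 1 intramolecular Diels–Alder reaction through the three-atom tether C10–C5–C6. C9 is controlled by the catalyst, which shields one face of the bound enone, and quaternary C8 by the endo placement of the tether carbonyl, which leads to the cis-fused hydrindenone with H9 and the propargyl arm on the same face, the isomer that is also favoured if C9 epimerises. The step needs enantioface selectivity, cis (endo) selectivity and chemoselectivity for the vinyl ketone over the allyl esters and the silylalkyne; these rest on the chiral Lewis acid, on carbonyl activation inside the tether together with the (E)-diene geometry (tether outside, propargyl arm inside) and the folding effect of the geminal diester, and on the vinyl ketone being the only activated 2π partner. The (S)-configured catalyst is proposed from the accepted model for s-trans enones, and its mirror image would be used if the opposite sense were found.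

Step 8
Reactants: 12 cis-hydrindenone diester
Product: 13 allyl (3aR,7aS)-3-oxo-6-(triisopropylsilyloxy)-7a-[3-(trimethylsilyl)prop-2-yn-1-yl]-3a,4,5,7a-tetrahydro-3H-indene-1-carboxylate (ring B 2-cyclopentenone: C10 ketone, C5=C6 bearing the allyl ester)
Conditions: Pd(OAc)2 (5 mol%), Ph2PCH2CH2PPh2 (5 mol%), MeCN, 80 °C
Reagents that add atoms: none
Why: zerovalent palladium formed in situ ionises one allyl ester, the carboxylate loses CO2, and the C6 palladium enolate undergoes β-hydride elimination of a C5 hydrogen (Tsuji decarboxylation–dehydrogenation), allylation at the congested C6 being disfavoured and C9 remaining in the more stable cis arrangement.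

Step 9
Reactants: 13 ring B enone
Product: 15 tertiary propionate (10α-propanoyloxy, 10β-(1-methoxypropa-1,2-dien-1-yl), C5=C6–CO2allyl, 8β-silylpropargyl, C13=C14 silyl enol ether), via lithium C10 alkoxide 14 (not isolated)
Conditions: methoxyallene, n-BuLi, THF, −78 °C; add 13, −78 °C; then (EtCO)2O, −78 → 0 °C
Reagents that add atoms: methoxyallene COC=C=C; propionic anhydride CCC(=O)OC(=O)CC
Why: 1-lithio-1-methoxyallene (an acryloyl anion equivalent) adds 1,2 to the C10 ketone from the convex β face of the cis-hydrindenone (syn to H9, anti to ring C), which sets C10 with its oxygen α, and the lithium alkoxide is acylated in situ.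

Step 10
Reactants: 15 tertiary propionate
Product: 16 γ-lactone (O–C10 α, C19=O, C4H(CH3) bonded to C5 on the α face, 5β-H, 10β-(1-methoxyallenyl), allyl ester at C6, 8β-silylpropargyl, C13=C14 silyl enol ether; C4 and C6 epimers)
Conditions: LiN(SiMe3)2 (1.1 equiv), THF, −78 °C; AcOH quench at −78 °C
Reagents that add atoms: none
Why: the propionate enolate, the only enolisable site, adds 5-exo-trig to C5 of the enoate (intramolecular Michael addition) from the α face because it is tethered to the C10 oxygen, which sets C5 in the cis-fused γ-lactone, while the low temperature and cold quench keep [3,3] rearrangements of the ester enolates from competing.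

Step 11
Reactants: 16 γ-lactone
Product: 17 keto alkyne (as 16 with the C13 ketone and an 8β-prop-2-ynyl arm)
Conditions: Bu4NF (2.5 equiv), AcOH (2.5 equiv), THF, 0 °C → rt
Reagents that add atoms: none
Why: fluoride cleaves the Si–O bond of the silyl enol ether to release the C13 ketone and the Si–C bond of the silylalkyne, under buffered conditions that leave the acid-labile methoxyallene intact.

Step 12
Reactants: 17 keto alkyne
Product: 18 tetracyclic carbinol (rings B, C, D and lactone; 13-hydroxy, 16-methylene; 10β-(1-methoxyallenyl); allyl ester at C6)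
Conditions: SmI2 (2.5 equiv), HMPA, t-BuOH, THF, −78 → 0 °C
Reagents that add atoms: none
Why: single-electron reduction of the C13 ketone gives a ketyl radical that adds 5-exo-dig to C16 of the axial propargyl arm (ketyl–alkyne cyclisation), reduction and protonation of the vinyl radical leave the exocyclic methylene, and the C13 configuration is dictated by the bicyclo[3.2.1]octane bridge.

Step 13
Reactants: 18 tetracyclic methoxyallene
Product: 19 vinyl ketone (10β-acryloyl; otherwise as 18)
Conditions: 5% aq. H2SO4, THF, 0 °C
Reagents that add atoms: water O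
Why: protonation of the allenyl enol ether at its central carbon and hydrolysis of the resulting oxocarbenium ion unmask the vinyl ketone, dilute acid at 0 °C sparing the tertiary allylic 13-ol.

Step 14
Reactants: 19 vinyl ketone
Product: 20 ring A ketone (allyl ester of the 13-hydroxy-16-ene 19,10-lactone with C1=O, C2H2, C3H2; 4β-methyl, 5β-H, 6β-ester, 9β-H)
Conditions: KOt-Bu (0.2 equiv), t-BuOH–THF, 0 °C → rt
Reagents that add atoms: none
Why: the lactone enolate at C4, more acidic and less hindered than the C6 ester position, adds 6-endo-trig to C3 of the vinyl ketone (intramolecular Michael addition) and closes ring A, the bridged bicycle allowing only one configuration at quaternary C4, while the reversible conditions epimerise C6 to the more stable 6β ester trans to C4.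

Step 15
Reactants: 20 ring A ketone
Product: 21 ring A enone (C1=O, C2=C3; otherwise as 20)
Conditions: IBX (2-iodoxybenzoic acid, 2.5 equiv), DMSO–fluorobenzene, 70 °C
Reagents that add atoms: none
Why: IBX dehydrogenation of the C1 ketone through its only possible enol (C1=C2, C10 being quaternary) gives the 2-en-1-one without creating a stereocenter.

Step 16
Reactants: 21 ring A enone
Product: 22 2β,3β-epoxy-1-ketone (otherwise as 21)
Conditions: t-BuOOH (in decane), DBU, CH2Cl2, 0 °C → rt
Reagents that add atoms: tert-butyl hydroperoxide CC(C)(C)OO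
Why: Weitz–Scheffer nucleophilic epoxidation in which the peroxide anion attacks C3 axially from the β face, away from the α lactone bridge and the axial C4–C19 bond, and to which the electron-rich 16,17-alkene is inert.

Step 17
Reactants: 22 epoxy ketone
Product: 23 7-allyl ester of the target gibberellin (1β-hydroxy, 2β,3β-epoxy, 13-hydroxy, 16-ene, 19,10-lactone)
Conditions: LiBH(s-Bu)3 (1.1 equiv), THF, −78 °C; then H2O
Reagents that add atoms: none
Why: the bulky hydride attacks the C1 carbonyl from the α (equatorial) side, anti to the β epoxide oxygen and away from the 1,3-diaxial H5, to give the axial 1β-ol cis to the epoxide, while esters, lactone and epoxide are inert at −78 °C.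

Step 18
Reactants: 23 7-allyl ester of the target gibberellin
Product: 24 target gibberellin, 2β,3β-epoxy-1β,13-dihydroxy-20-norgibberell-16-ene-7,19-dioic acid 19,10-lactone
Conditions: Pd(PPh3)4 (5 mol%), morpholine (3 equiv), THF, rt; then dilute aq. citric acid
Reagents that add atoms: none
Why: zerovalent palladium ionises the allyl ester to a π-allyl complex that is trapped by morpholine (Tsuji–Trost deallylation), releasing the C7 acid under near-neutral conditions that spare the epoxide, the lactone and the tertiary allylic alcohol.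

**Compound list**

1 | diallyl malonate | C=CCOC(=O)CC(=O)OCC=C | starting material
2 | 2-chloro-N-methoxy-N-methylacetamide | CON(C)C(=O)CCl | starting material
3 | diallyl 2-{2-[methoxy(methyl)amino]-2-oxoethyl}malonate | C=CCOC(=O)C(CC(=O)N(C)OC)C(=O)OCC=C | intermediate
4 | but-3-yn-2-ol (racemic) | CC(O)C#C | starting material
5 | 3-bromo-1-(trimethylsilyl)prop-1-yne | C[Si](C)(C)C#CCBr | starting material
6 | 7-(trimethylsilyl)hepta-3,6-diyn-2-ol (racemic) | CC(O)C#CCC#C[Si](C)(C)C | intermediate
7 | 7-(trimethylsilyl)hepta-3,6-diyn-2-one | CC(=O)C#CCC#C[Si](C)(C)C | intermediate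
8 | diallyl 2-{2-[methoxy(methyl)amino]-2-oxoethyl}-2-[(4E)-6-oxo-1-(trimethylsilyl)hept-4-en-1-yn-4-yl]malonate | CC(=O)/C=C(\CC#C[Si](C)(C)C)C(CC(=O)N(C)OC)(C(=O)OCC=C)C(=O)OCC=C | intermediate
9 | diallyl 2-{2-[methoxy(methyl)amino]-2-oxoethyl}-2-[(4E)-6-(triisopropylsilyloxy)-1-(trimethylsilyl)hepta-4,6-dien-1-yn-4-yl]malonate | C=C(O[Si](C(C)C)(C(C)C)C(C)C)/C=C(\CC#C[Si](C)(C)C)C(CC(=O)N(C)OC)(C(=O)OCC=C)C(=O)OCC=C | intermediate
10 | bromomagnesium N-methoxy-N-methyl hemiaminal from 9 and vinylmagnesium bromide | C=CC(O[Mg]Br)(N(C)OC)CC(C(=O)OCC=C)(C(=O)OCC=C)/C(CC#C[Si](C)(C)C)=C/C(=C)O[Si](C(C)C)(C(C)C)C(C)C | intermediate (not isolated)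
11 | diallyl 2-(2-oxobut-3-en-1-yl)-2-[(4E)-6-(triisopropylsilyloxy)-1-(trimethylsilyl)hepta-4,6-dien-1-yn-4-yl]malonate | C=CC(=O)CC(C(=O)OCC=C)(C(=O)OCC=C)/C(CC#C[Si](C)(C)C)=C/C(=C)O[Si](C(C)C)(C(C)C)C(C)C | intermediate
12 | diallyl (3aR,7aS)-3-oxo-6-(triisopropylsilyloxy)-7a-[3-(trimethylsilyl)prop-2-yn-1-yl]-2,3,3a,4,5,7a-hexahydro-1H-indene-1,1-dicarboxylate | O=C1CC(C(=O)OCC=C)(C(=O)OCC=C)[C@@]2(CC#C[Si](C)(C)C)C=C(O[Si](C(C)C)(C(C)C)C(C)C)CC[C@@H]12 | intermediate
13 | allyl (3aR,7aS)-3-oxo-6-(triisopropylsilyloxy)-7a-[3-(trimethylsilyl)prop-2-yn-1-yl]-3a,4,5,7a-tetrahydro-3H-indene-1-carboxylate | O=C1C=C(C(=O)OCC=C)[C@@]2(CC#C[Si](C)(C)C)C=C(O[Si](C(C)C)(C(C)C)C(C)C)CC[C@@H]12 | intermediate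
14 | lithium C10 alkoxide: 13 after β-face addition of 1-methoxyallen-1-yl at C10 | [Li]O[C@@]1(C(OC)=C=C)C=C(C(=O)OCC=C)[C@@]2(CC#C[Si](C)(C)C)C=C(O[Si](C(C)C)(C(C)C)C(C)C)CC[C@@H]12 | intermediate (not isolated)
15 | tertiary propionate: 10α-propanoyloxy-10β-(1-methoxyallenyl) derivative with C5=C6–CO2allyl | CCC(=O)O[C@@]1(C(OC)=C=C)C=C(C(=O)OCC=C)[C@@]2(CC#C[Si](C)(C)C)C=C(O[Si](C(C)C)(C(C)C)C(C)C)CC[C@@H]12 | intermediate
16 | γ-lactone (19,10α-lactone, C4 on C5α, 10β-methoxyallenyl, C6 allyl ester, 8β-silylpropargyl, C13 silyl enol ether; C4/C6 epimers) | C=C=C(OC)[C@]12OC(=O)C(C)[C@H]1C(C(=O)OCC=C)[C@@]3(CC#C[Si](C)(C)C)C=C(O[Si](C(C)C)(C(C)C)C(C)C)CC[C@@H]23 | intermediate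
17 | keto alkyne (as 16 with C13 ketone and 8β-prop-2-ynyl; C4/C6 epimers) | C=C=C(OC)[C@]12OC(=O)C(C)[C@H]1C(C(=O)OCC=C)[C@@]3(CC#C)CC(=O)CC[C@@H]23 | intermediate
18 | tetracyclic carbinol (13-hydroxy, 16-methylene, 10β-methoxyallenyl, 19,10-lactone, C6 allyl ester; C4/C6 epimers) | C=C1C[C@]23C[C@@]1(O)CC[C@H]2[C@@]1(C(OC)=C=C)OC(=O)C(C)[C@H]1C3C(=O)OCC=C | intermediate
19 | vinyl ketone (10β-acryloyl; otherwise as 18; C4/C6 epimers) | C=C1C[C@]23C[C@@]1(O)CC[C@H]2[C@@]1(C(=O)C=C)OC(=O)C(C)[C@H]1C3C(=O)OCC=C | intermediate
20 | ring A ketone: allyl ester of the 13-hydroxy-16-ene 19,10-lactone with C1=O | C=C1C[C@]23C[C@@]1(O)CC[C@H]2[C@@]12OC(=O)[C@@](C)([C@H]1[C@@H]3C(=O)OCC=C)CCC2=O | intermediate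
21 | ring A enone (C1=O, C2=C3) | C=C1C[C@]23C[C@@]1(O)CC[C@H]2[C@@]12OC(=O)[C@@](C)([C@H]1[C@@H]3C(=O)OCC=C)C=CC2=O | intermediate
22 | 2β,3β-epoxy-1-ketone | C=C1C[C@]23C[C@@]1(O)CC[C@H]2[C@@]12OC(=O)[C@@](C)([C@H]1[C@@H]3C(=O)OCC=C)[C@H]1O[C@H]1C2=O | intermediate
23 | 7-allyl ester of the target gibberellin (1β,13-dihydroxy-2β,3β-epoxy-16-ene 19,10-lactone) | C=C1C[C@]23C[C@@]1(O)CC[C@H]2[C@@]12OC(=O)[C@@](C)([C@H]1[C@@H]3C(=O)OCC=C)[C@H]1O[C@H]1[C@H]2O | intermediate
24 | target gibberellin: 2β,3β-epoxy-1β,13-dihydroxy-20-norgibberell-16-ene-7,19-dioic acid 19,10-lactone (α/β as defined in the remark) | C=C1C[C@]23C[C@@]1(O)CC[C@H]2[C@@]12OC(=O)[C@@](C)([C@H]1[C@@H]3C(=O)O)[C@H]1O[C@H]1[C@H]2O | target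

**Step count and risks**

Total step count: 18. Longest linear sequence: 17 steps (steps 2–18, from but-3-yn-2-ol).

Steps most likely to fail:

Step 7. What may go wrong: the cycloaddition at the 1,1-disubstituted diene terminus may be slow at the low temperature needed for catalyst control, and a competing uncatalysed or stepwise Mukaiyama–Michael pathway would erode enantioface selectivity. Fallback (resolution in place of asymmetric catalysis), setting out from 11 and coming back at 12: trienone 11 is cyclised thermally (toluene, 90 °C, BHT), the ring-fusion centre C9 is equilibrated to the cis isomer with DBU, and the racemate, made up of 12 and its enantiomer ent-12 F1, is resolved by preparative chromatography on a chiral stationary phase; 12 rejoins the route at step 8.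

Step 4. What may go wrong: the strongly basic tertiary malonate anion may isomerise the skipped diynone 7 (propargyl–allenyl shift) before conjugate addition. Fallback (quaternary centre by alkylation instead of by conjugate addition), setting out from 1 and 7 and coming back at 8: the much less basic parent malonate 1 is added to 7 (Cs2CO3 cat., THF, −20 °C) to give diallyl 2-[(4E)-6-oxo-1-(trimethylsilyl)hept-4-en-1-yn-4-yl]malonate F2, whose stabilised anion (NaH, NaI, THF, 0 °C) is alkylated at the malonate carbon with chloroamide 2, returning to 8.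

Step 8. What may go wrong: the C6 palladium enolate may be captured by the π-allyl fragment (decarboxylative allylation) or protonated instead of undergoing β-hydride elimination. Fallback (stepwise decarboxylation, then selenoxide elimination), setting out from 12 and coming back at 13: 12 is treated with Pd(OAc)2, PPh3 and HCO2H–Et3N (decarboxylation–hydrogenolysis) to give the mono-allyl ester F3; kinetic enolisation of the C10 ketone towards C5 (LiN(i-Pr)2, THF, −78 °C) and trapping with PhSeCl give the C5 phenylselanyl ketone F4; oxidation with H2O2 and syn-elimination of the selenoxide across C5–C6 returns to enone 13.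

**Further compounds**

F1 | step 7 | diallyl (3aS,7aR)-3-oxo-6-(triisopropylsilyloxy)-7a-[3-(trimethylsilyl)prop-2-yn-1-yl]-2,3,3a,4,5,7a-hexahydro-1H-indene-1,1-dicarboxylate (ent-12) | O=C1CC(C(=O)OCC=C)(C(=O)OCC=C)[C@]2(CC#C[Si](C)(C)C)C=C(O[Si](C(C)C)(C(C)C)C(C)C)CC[C@H]12
F2 | step 4 | diallyl 2-[(4E)-6-oxo-1-(trimethylsilyl)hept-4-en-1-yn-4-yl]malonate | CC(=O)/C=C(\CC#C[Si](C)(C)C)C(C(=O)OCC=C)C(=O)OCC=C
F3 | step 8 | allyl (3aR,7aS)-3-oxo-6-(triisopropylsilyloxy)-7a-[3-(trimethylsilyl)prop-2-yn-1-yl]-2,3,3a,4,5,7a-hexahydro-1H-indene-1-carboxylate (C6 epimers) | O=C1CC(C(=O)OCC=C)[C@@]2(CC#C[Si](C)(C)C)C=C(O[Si](C(C)C)(C(C)C)C(C)C)CC[C@@H]12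
F4 | step 8 | C5 phenylselanyl derivative of F3 (C5/C6 epimers) | O=C1C([Se]c3ccccc3)C(C(=O)OCC=C)[C@@]2(CC#C[Si](C)(C)C)C=C(O[Si](C(C)C)(C(C)C)C(C)C)CC[C@@H]12
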